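**Plan**
1. Central ring numbering: C1 bears the CH2CH2 bridge, C2 the 4-hydroxybenzyl group, C3 the OH, C5 the OMe. The enabling feature is that C1 and C2 carry two neighbouring benzylic carbons, with an oxygen on C3 beside them.
2. Retrosynthesis: (a) the diarylmethane CH2 on C2 is raised to C=O, C3-OH is masked as OMe and the two outer phenols as benzyl ethers. (b) The CH2–CH2 bond of the bridge and the C(=O)–aryl bond are cut together, which ties the two benzylic carbons to each other as the CH2–C(=O) edge of 3,5-dimethoxybenzocyclobutenone. (c) That four-membered ring is cut to 3,5-dimethoxybenzyne and a ketene acetal.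
3. Forward: all three benzene rings are bought, and the only ring made is the temporary cyclobutenone (aryne [2+2]). It is opened in a three-component step: an aryllithium adds to its C=O, the alkoxide opens to an o-quinodimethane dienolate, and this is benzylated at its CH2 terminus.
4. The ketone left on C2 then directs cleavage of the adjacent C3-OMe only, which differentiates two methoxy groups that came from a symmetric bromide. It is finally removed together with both benzyl groups by hydrogenolysis.
5. Stereochemistry: none has to be set. The only stereocentres on the way (carbinol carbons) are transient and end as C=O or CH2.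

Key step: step 3

Remark: every sp3 carbon of the target is CH2 or CH3 and there is no stereogenic axis or double bond. The compound is therefore achiral and the given structure is a single species that needs no enantiocontrol.

**Step 1**
Reactants: 1 1-bromo-3,5-dimethoxybenzene; 2 1,1-diethoxyethene
Product: 5 3,5-dimethoxybicyclo[4.2.0]octa-1,3,5-trien-7-one, via 3,5-dimethoxybenzyne 3 (not isolated), via diethyl acetal 4 (not isolated)
Conditions: NaNH2, THF, reflux; then 1 M HCl, THF, rt
Reagents that add atoms: water, O
Why: Aryne [2+2] cycloaddition with a ketene acetal followed by acetal hydrolysis, in which amide removes H-2 between Br and OMe, bromide leaves (both possible arynes are identical by symmetry), and the nucleophilic CH2 of 2 attacks the aryne carbon remote from the flanking methoxy group so that the acetal carbon, later C=O, ends up next to that methoxy group.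

**Step 2**
Reactants: 6 [2-(benzyloxy)phenyl]methanol
Product: 7 1-(benzyloxy)-2-(bromomethyl)benzene
Conditions: PBr3, Et2O, 0 °C
Reagents that add atoms: phosphorus tribromide, BrP(Br)Br
Why: Standard bromination of a primary benzylic alcohol (SN2 on the phosphite ester), under which the aryl benzyl ether is inert, and the bromide is used freshly made.

**Step 3**
Reactants: 5 3,5-dimethoxybicyclo[4.2.0]octa-1,3,5-trien-7-one; 7 1-(benzyloxy)-2-(bromomethyl)benzene; 8 1-(benzyloxy)-4-bromobenzene
Product: 12 [4-(benzyloxy)phenyl](2-{2-[2-(benzyloxy)phenyl]ethyl}-4,6-dimethoxyphenyl)methanone, via aryllithium 9 (not isolated), via lithium benzocyclobutenoxide 10 (not isolated), via lithium dienolate 11 (not isolated)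
Conditions: 8, n-BuLi, THF, −78 °C; add 5, −78 °C; add 7, DMPU, −78 °C → rt; aq. NH4Cl
Reagents that add atoms: none
Why: Proposed new method: aryllithium 9 adds to the strained carbonyl of 5 (enolisation would create a benzocyclobutadiene-type enolate and is not expected), the oxido group of 10 accelerates conrotatory 4π electrocyclic opening of the C7–C8 bond with the oxygen turning outward, and the CH2 terminus of the resulting α-oxido-o-quinodimethane 11, which is at the same time the laterally metalated form of a 2-methylbenzophenone, displaces bromide from 7 (SN2), so that the CH2–CH2 bond forms while the central ring regains its aromaticity. The closest known reaction types are the oxyanion-accelerated opening of benzocyclobutenoxides with capture of the o-quinodimethane by dienophiles or aldehydes and the benzylation of laterally lithiated 2,4-dimethoxy-6-methylbenzoates; the untested part is their merger in one flask with a benzylic halide as the terminating electrophile. No ring is closed (the temporary four-membered ring is opened) and no stereocentre is created in the product, since the racemic carbinolate carbon of 10 ends as the planar carbonyl carbon of 12. The step needs site selectivity within the ambident anion 11 (O, ring carbon C2, exocyclic CH2), and only attack through CH2 restores the benzene ring, which should secure C-alkylation there. It also needs the anion on the methyl-derived carbon and nowhere else, which deprotonation of a 2-benzyltoluene could not deliver because the diarylmethane CH2 is the more acidic site; here the anion is born regiospecifically from the C–C bond that breaks and the competing site is held at the ketone level. The hindered tertiary alkoxide 10 is a poor partner for 7 before it opens, 1-bromobutane from the exchange is far less reactive than the benzylic bromide, and remetalation of 12 is disfavoured by allylic strain in the substituted dienolate, which should limit O-benzylation, butylation and double benzylation.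

**Step 4**
Reactants: 12 [4-(benzyloxy)phenyl](2-{2-[2-(benzyloxy)phenyl]ethyl}-4,6-dimethoxyphenyl)methanone
Product: 13 [4-(benzyloxy)phenyl](2-{2-[2-(benzyloxy)phenyl]ethyl}-6-hydroxy-4-methoxyphenyl)methanone
Conditions: MgI2 (anhydrous), Et2O–toluene, 80 °C; dilute HCl work-up
Reagents that add atoms: none
Why: Chelation-controlled aryl methyl ether cleavage, in which Mg(II) bridges the ketone oxygen and the ortho methoxy oxygen and iodide removes that methyl group by SN2, while the para methoxy group and the two remote benzyl ethers cannot chelate, and any stray debenzylation would be harmless because step 5 removes those groups anyway.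

**Step 5**
Reactants: 13 [4-(benzyloxy)phenyl](2-{2-[2-(benzyloxy)phenyl]ethyl}-6-hydroxy-4-methoxyphenyl)methanone
Product: 16 2-(4-hydroxybenzyl)-3-[2-(2-hydroxyphenyl)ethyl]-5-methoxyphenol, via triphenolic ketone 14 (not isolated), via benzhydrol 15 (not isolated)
Conditions: H2 (4 atm), 10% Pd/C, EtOH–AcOH, cat. HCl, rt → 40 °C
Reagents that add atoms: none
Why: Catalytic hydrogenolysis, in which the O-benzyl groups should go first, the diaryl ketone is hydrogenated to the benzhydrol, and its doubly benzylic C–O bond, labilised in acid by the ortho and para hydroxy groups (quinone-methide-type ionisation), is cleaved to CH2 without touching the aryl methyl ether or the phenols.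

**Compound list**
1 | 1-bromo-3,5-dimethoxybenzene | COc1cc(Br)cc(OC)c1 | starting material
2 | 1,1-diethoxyethene (ketene diethyl acetal) | C=C(OCC)OCC | starting material
3 | 3,5-dimethoxybenzyne (triple bond C1–C2, OMe on C3 and C5) | COC1=CC(OC)=CC#C1 | intermediate
4 | 7,7-diethoxy-3,5-dimethoxybicyclo[4.2.0]octa-1,3,5-triene | CCOC1(OCC)Cc2cc(OC)cc(OC)c12 | intermediate
5 | 3,5-dimethoxybicyclo[4.2.0]octa-1,3,5-trien-7-one (C=O on the fusion carbon next to 5-OMe) | COc1cc2CC(=O)c2c(OC)c1 | intermediate
6 | [2-(benzyloxy)phenyl]methanol | OCc1ccccc1OCc1ccccc1 | starting material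
7 | 1-(benzyloxy)-2-(bromomethyl)benzene | BrCc1ccccc1OCc1ccccc1 | intermediate
8 | 1-(benzyloxy)-4-bromobenzene | Brc1ccc(OCc2ccccc2)cc1 | starting material
9 | [4-(benzyloxy)phenyl]lithium | [Li]c1ccc(OCc2ccccc2)cc1 | intermediate
10 | lithium 7-[4-(benzyloxy)phenyl]-3,5-dimethoxybicyclo[4.2.0]octa-1,3,5-trien-7-olate (racemic) | COc1cc2CC([O-])(c3ccc(OCc4ccccc4)cc3)c2c(OC)c1.[Li+] | intermediate
11 | lithium dienolate (α-oxido-o-quinodimethane; oxido group expected outward, cis to the C–OMe ring carbon) | C=C1C=C(OC)C=C(OC)/C1=C(\[O-])c1ccc(OCc2ccccc2)cc1.[Li+] | intermediate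
12 | [4-(benzyloxy)phenyl](2-{2-[2-(benzyloxy)phenyl]ethyl}-4,6-dimethoxyphenyl)methanone | COc1cc(OC)c(C(=O)c2ccc(OCc3ccccc3)cc2)c(CCc2ccccc2OCc2ccccc2)c1 | intermediate
13 | [4-(benzyloxy)phenyl](2-{2-[2-(benzyloxy)phenyl]ethyl}-6-hydroxy-4-methoxyphenyl)methanone | COc1cc(O)c(C(=O)c2ccc(OCc3ccccc3)cc2)c(CCc2ccccc2OCc2ccccc2)c1 | intermediate
14 | (4-hydroxyphenyl){2-hydroxy-6-[2-(2-hydroxyphenyl)ethyl]-4-methoxyphenyl}methanone | COc1cc(O)c(C(=O)c2ccc(O)cc2)c(CCc2ccccc2O)c1 | intermediate
15 | 2-[hydroxy(4-hydroxyphenyl)methyl]-3-[2-(2-hydroxyphenyl)ethyl]-5-methoxyphenol (racemic) | COc1cc(O)c(C(O)c2ccc(O)cc2)c(CCc2ccccc2O)c1 | intermediate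
16 | 2-(4-hydroxybenzyl)-3-[2-(2-hydroxyphenyl)ethyl]-5-methoxyphenol (achiral) | COc1cc(O)c(Cc2ccc(O)cc2)c(CCc2ccccc2O)c1 | target

**Total step count:** 5. **Longest linear sequence:** 4 (steps 1, 3, 4, 5).

**Steps most likely to fail**

**Step 3 (bears the label).**
- The dienolate may be lost before it is benzylated. Possible causes are proton exchange with the product ketone followed by over-alkylation, 6π closure onto the inward aryl ring, or ring opening of the lithium alkoxide that is too slow.
- The fallback uses known chemistry only, sets out from 7 and 8 and returns at 12.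
- Purchased methyl 2,4-dimethoxy-6-methylbenzoate F1 is laterally lithiated (LDA, THF, −78 °C) and benzylated with 7 to methyl 2-{2-[2-(benzyloxy)phenyl]ethyl}-4,6-dimethoxybenzoate F2.
- LiAlH4 reduction should give (2-{2-[2-(benzyloxy)phenyl]ethyl}-4,6-dimethoxyphenyl)methanol F3, and MnO2 oxidation 2-{2-[2-(benzyloxy)phenyl]ethyl}-4,6-dimethoxybenzaldehyde F4.
- Addition of aryllithium 9 (from 8 and n-BuLi) gives racemic [4-(benzyloxy)phenyl](2-{2-[2-(benzyloxy)phenyl]ethyl}-4,6-dimethoxyphenyl)methanol F5, and Dess–Martin oxidation leads to 12.

**Step 5.**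
- After loss of the benzyl groups, hydrogenation may stall at the di-ortho-substituted, hydrogen-bonded ketone.
- The fallback replaces surface hydrogenolysis by an ortho-hydroxyl-assisted hydride deoxygenation. It sets out from 13 and returns at 16.
- Compound 13 is acylated (ClCO2Et, Et3N, THF, 0 °C) to 2-[4-(benzyloxy)benzoyl]-3-{2-[2-(benzyloxy)phenyl]ethyl}-5-methoxyphenyl ethyl carbonate F6.
- NaBH4 in THF–H2O reduces the ketone, the carbonate migrates to the new alkoxide and leaves, and the o-quinone methide takes up a second hydride. This gives 2-[4-(benzyloxy)benzyl]-3-{2-[2-(benzyloxy)phenyl]ethyl}-5-methoxyphenol F7.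
- Plain O-debenzylation (H2, Pd/C, EtOAc–EtOH, neutral) then gives 16.

**Step 1.**
- The aryne may be captured by amide, the ketene acetal may polymerise, or metalation may occur unproductively between the two methoxy groups.
- The fallback changes the two-carbon partner and the oxidation level. It sets out from 1 and returns at 5.
- Compound 1 is treated with LiTMP in THF in the presence of lithium ethenolate, generated by cleavage of THF with n-BuLi.
- The aryne–enolate [2+2], with the same regiochemical bias, should give 3,5-dimethoxybicyclo[4.2.0]octa-1,3,5-trien-7-ol F8, which Dess–Martin periodinane oxidises to 5.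

**Further compounds**
F1 | step 3 | methyl 2,4-dimethoxy-6-methylbenzoate (purchased) | COC(=O)c1c(C)cc(OC)cc1OC
F2 | step 3 | methyl 2-{2-[2-(benzyloxy)phenyl]ethyl}-4,6-dimethoxybenzoate | COC(=O)c1c(CCc2ccccc2OCc2ccccc2)cc(OC)cc1OC
F3 | step 3 | (2-{2-[2-(benzyloxy)phenyl]ethyl}-4,6-dimethoxyphenyl)methanol | OCc1c(CCc2ccccc2OCc2ccccc2)cc(OC)cc1OC
F4 | step 3 | 2-{2-[2-(benzyloxy)phenyl]ethyl}-4,6-dimethoxybenzaldehyde | O=Cc1c(CCc2ccccc2OCc2ccccc2)cc(OC)cc1OC
F5 | step 3 | [4-(benzyloxy)phenyl](2-{2-[2-(benzyloxy)phenyl]ethyl}-4,6-dimethoxyphenyl)methanol (racemic) | OC(c1ccc(OCc2ccccc2)cc1)c1c(CCc2ccccc2OCc2ccccc2)cc(OC)cc1OC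
F6 | step 5 | 2-[4-(benzyloxy)benzoyl]-3-{2-[2-(benzyloxy)phenyl]ethyl}-5-methoxyphenyl ethyl carbonate | COc1cc(OC(=O)OCC)c(C(=O)c2ccc(OCc3ccccc3)cc2)c(CCc2ccccc2OCc2ccccc2)c1
F7 | step 5 | 2-[4-(benzyloxy)benzyl]-3-{2-[2-(benzyloxy)phenyl]ethyl}-5-methoxyphenol | COc1cc(O)c(Cc2ccc(OCc3ccccc3)cc2)c(CCc2ccccc2OCc2ccccc2)c1
F8 | step 1 | 3,5-dimethoxybicyclo[4.2.0]octa-1,3,5-trien-7-ol (racemic) | COc1cc2CC(O)c2c(OC)c1
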